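A one-step world has one rate law and one clock, but these flasks have three steps, and one of them feeds on its own by-product.

    substrate + reagent + by-product → product + 2 by-product (k1 = 0.0221 /M²/s)
    substrate + reagent → product + by-product (k2 = 1.11 × 10⁻⁶ /M/s)
    gas ⇌ reagent, rate k3*(csat - [reagent]) (k3 = 2.71 × 10⁻⁵ /s, csat = 30 mM)

the same everywhere: substrate 0.10 M; gas 30 mM (held)

| charge | time |
|---|---|
| green | 2.0 d |
| red | 4.0 d |
| blue | 8.0 d |

1. which of these there is most of at the end, counted by the substrate in it, green (product / substrate)
2. which of these there is most of at the end, counted by the substrate in it, red (product / substrate)
3. which of these there is most of at the end, counted by the substrate in it, blue (product / substrate)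
4. amount of the one of these that there is most of at the end, in percent of the substrate charged, green
5. amount of the one of these that there is most of at the end, in percent of the substrate charged, red
6. amount of the one of these that there is most of at the end, in percent of the substrate charged, blue

At first no reagent is dissolved, and [reagent] climbs toward 30 mM with a lag of 0.427 d. Step 2 alone needs 72 d to halve the reagent, far longer than that lag, so we treat the transfer as done and hold [reagent] at saturation.

In the middle, substrate is nearly whole and the flask is pseudo-first-order in [by-product] plus a seed, the ratio of the two rate constants, 5.02 × 10⁻⁵ M. That sum grows by a factor e every 0.175 d. Meanwhile the gas can deliver at most 0.0702 M/d, and demand reaches this ceiling at [by-product] = 0.0123 M.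

We call the moment of that meeting the takeover time: the lag, plus the growth time multiplied by the logarithm of the transfer coefficient over the uncatalysed pseudo-first-order constant at the charged substrate. For these charges it comes to 1.39 d.

After takeover, transfer is the rate-limiting step. Running at the ceiling, we reach 55.3 % product in green at 2.0 d. That is a rough figure, since inflow equals the ceiling just when [reagent] is nil, and the dissolved stock also gets drawn down. So we call green close. The whole charge takes until 2.64 d, earlier than red's reading, so we expect product in red and blue.

The forecast differs from us on green, choosing substrate at 59 %. For red it gives product at 99.4 % and for blue product at 100 %, holding that after an induction “gas transfer limits the rate”.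

The flask gives substrate at 59.3 % in green, product at 99.5 % in red and product at 100 % in blue. In green, reagent was made 3.17 times as fast as it was used at 0.837 d and 0.846 times at 2.00 d; the takeover falls later than the first reading and earlier than the second. Blue's product moves by 6 points if read as early as 3.38 d. With 0.025 M of substrate, demand could meet the ceiling only at [by-product] = 0.0490 M, more than that charge can yield, so this neighbour has no takeover time, and at 2.00 d it still holds 98.3 % substrate.

The constants come from no measurement; the rest is arithmetic.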